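Everything rests on the C9–C10 bond of ring B. The precursor is a monocyclic ring A alkene (C1=C10) whose C-5 side chain carries the C-6 carbinol and a Morita–Baylis–Hillman-type acrylate with a pivalate at C-7. Iron-hydride hydrogen-atom transfer gives the tertiary C-10 radical, which adds 6-endo to C-9; loss of the C-7 pivalate then leaves the C7=C8–C17 enoate. One operation thus closes ring B and sets the C-10 quaternary and C-9 centres, exploiting the 1,4-relation of O-6 and C-9 across that enoate. A single CBS-made carbinol (C-1) is relayed to C-5 and C-6 by allylboration and then erased. Ring A and the butenolide are purchased rings, so ring B is closed last.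

Key step: step 9

Remark (numbering): labdane numbering is used throughout. Ring A is C-1 to C-5 and C-10, ring B is C-5 to C-10, C-17 is the carboxyl carbon on C-8, C-11 and C-12 are the ethylene link, and C-13 to C-16 are the butenolide.

Remark (assumption): the pivaloyloxy carbon C-7 is carried as a mixture of epimers because step 9 turns it into an sp2 carbon; 2,2-dimethoxyacetaldehyde is used in anhydrous form, obtained from its commercial aqueous solution.

Step 1
Reactants: 1 2,4,4-trimethylcyclohex-2-en-1-one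
Product: 2 (1S)-2,4,4-trimethylcyclohex-2-en-1-ol
Conditions: (R)-2-methyl-CBS-oxazaborolidine (10 mol %), BH3·SMe2, THF, −20 °C; MeOH quench, aqueous work-up
Reagents that add atoms: none
Why: Corey–Bakshi–Shibata reduction delivers hydride 1,2 to the ketone with the 2-methyl-alkene side as the large group, so the (R)-catalyst should set the C-1 carbinol as (S); this is the only stereocentre made by catalysis.

Step 2
Reactants: 2 (1S)-2,4,4-trimethylcyclohex-2-en-1-ol
Product: 3 (1S)-2,4,4-trimethylcyclohex-2-en-1-yl acetate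
Conditions: Ac2O, pyridine, DMAP (cat.), CH2Cl2, 0 °C to rt
Reagents that add atoms: acetic anhydride, CC(=O)OC(C)=O
Why: DMAP-catalysed O-acylation of the secondary allylic alcohol leaves C-1 untouched and supplies the leaving group for the borylation.

Step 3
Reactants: 3 (1S)-2,4,4-trimethylcyclohex-2-en-1-yl acetate
Product: 4 4,4,5,5-tetramethyl-2-[(1R)-2,4,4-trimethylcyclohex-2-en-1-yl]-1,3,2-dioxaborolane
Conditions: B2pin2, Pd2(dba)3 (2.5 mol %), DMSO, 50 °C
Reagents that add atoms: bis(pinacolato)diboron, CC1(C)OB(OC1(C)C)B1OC(C)(C)C(C)(C)O1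
Why: Miyaura allylic borylation, in which zerovalent palladium ionizes the acetate with inversion and the boryl group passes from palladium to the less hindered C-1 terminus of the π-allyl (the C-5 terminus is neopentylic), so net inversion should place boron on the β-face as the (R)-allylboronate.

Step 4
Reactants: 5 4-bromobut-1-yne
Product: 7 tert-butyl 5-bromopent-2-ynoate, via (4-bromobut-1-yn-1-yl)lithium 6 (not isolated)
Conditions: n-BuLi, THF, −78 °C; then Boc2O, −78 to 0 °C; aqueous NH4Cl
Reagents that add atoms: di-tert-butyl dicarbonate, CC(C)(C)OC(=O)OC(=O)OC(C)(C)C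
Why: Acetylide C-acylation: the terminal alkyne is deprotonated at −78 °C, where the primary bromide survives, and the acetylide is trapped by Boc2O as the tert-butyl ynoate.

Step 5
Reactants: 7 tert-butyl 5-bromopent-2-ynoate; 8 2,2-dimethoxyacetaldehyde
Product: 10 tert-butyl (2Z)-5-bromo-2-(1-hydroxy-2,2-dimethoxyethyl)pent-2-enoate (racemic), via vinylalane 9 (not isolated)
Conditions: iBu2AlH, N-methylmorpholine N-oxide, THF, 0 °C; then 8, 0 °C to rt; aqueous potassium sodium tartrate
Reagents that add atoms: none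
Why: Vinylalumination (syn hydroalumination of the ynoate, then 1,2-addition of the α-aluminoacrylate to the aldehyde with retention) should give the Morita–Baylis–Hillman-type adduct with the bromoethyl arm cis to the ester, the (Z)-geometry that step 9 needs; the new carbinol centre C-7 is racemic and is destroyed later.

Step 6
Reactants: 10 tert-butyl (2Z)-5-bromo-2-(1-hydroxy-2,2-dimethoxyethyl)pent-2-enoate
Product: 11 tert-butyl (2Z)-5-bromo-2-[1-(2,2-dimethylpropanoyloxy)-2,2-dimethoxyethyl]pent-2-enoate (racemic)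
Conditions: pivaloyl chloride, pyridine, DMAP (cat.), CH2Cl2, 0 °C to rt
Reagents that add atoms: pivaloyl chloride, CC(C)(C)C(Cl)=O
Why: O-Acylation turns the C-7 hydroxyl into the allylic leaving group for step 9; the pivalate is chosen because it resists migration to the neighbouring hydroxyl that appears in step 8.

Step 7
Reactants: 11 tert-butyl (2Z)-5-bromo-2-[1-(2,2-dimethylpropanoyloxy)-2,2-dimethoxyethyl]pent-2-enoate
Product: 12 tert-butyl (2Z)-5-bromo-2-[1-(2,2-dimethylpropanoyloxy)-2-oxoethyl]pent-2-enoate (racemic)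
Conditions: LiBF4, MeCN/H2O (98:2), 60 °C
Reagents that add atoms: water, O
Why: Lewis acid-mediated acetal hydrolysis under nearly neutral conditions should free the C-6 aldehyde while the tert-butyl ester, the pivalate and the primary bromide survive; the aldehyde is used at once.

Step 8
Reactants: 4 4,4,5,5-tetramethyl-2-[(1R)-2,4,4-trimethylcyclohex-2-en-1-yl]-1,3,2-dioxaborolane; 12 tert-butyl (2Z)-5-bromo-2-[1-(2,2-dimethylpropanoyloxy)-2-oxoethyl]pent-2-enoate
Product: 13 tert-butyl (2Z)-5-bromo-2-{(2R)-1-(2,2-dimethylpropanoyloxy)-2-hydroxy-2-[(1S)-2,6,6-trimethylcyclohex-2-en-1-yl]ethyl}pent-2-enoate (5S,6R in labdane numbering; both C-7 epimers)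
Conditions: toluene, 4 Å molecular sieves, rt to 45 °C; then pH 7 phosphate buffer
Reagents that add atoms: none
Why: Allylboration through a closed chair transition state (suprafacial SE2′): the C5–C6 bond forms on the face that carried boron, so C-1 sets C-5 (S) before it becomes sp2, and because the ring holds C-4 cis to C-1 (a Z-crotyl-type reagent, C-4 axial, aldehyde substituent equatorial) the syn adduct with (R)-configured C-6, the later 6α-oxygen, should form; the C-7 epimers are carried on together.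

Step 9
Reactants: 13 tert-butyl (2Z)-5-bromo-2-{(2R)-1-(2,2-dimethylpropanoyloxy)-2-hydroxy-2-[(1S)-2,6,6-trimethylcyclohex-2-en-1-yl]ethyl}pent-2-enoate
Product: 14 tert-butyl (1R,4S,4aS,8aR)-1-(2-bromoethyl)-4-hydroxy-5,5,8a-trimethyl-1,4,4a,5,6,7,8,8a-octahydronaphthalene-2-carboxylate (5S,6S,9R,10R in labdane numbering)
Conditions: Fe(acac)3 (0.5 equiv), PhSiH3 (3 equiv), degassed EtOH (0.02 M), 60 °C
Reagents that add atoms: none
Why: Hydrogen-atom transfer from the iron hydride to C-1 of the trisubstituted ring alkene gives the tertiary C-10 radical, which adds to C-9 of the acrylate; the C-8 radical is reduced by divalent iron to the ester enolate, which expels the C-7 pivalate (E1cB) and leaves the C7=C8 enoate. The closest known reaction type is the iron-hydride reductive olefin coupling (Giese addition), including its addition–elimination form with Morita–Baylis–Hillman acetates, here run intramolecularly. Ring B closes in the 6-endo-trig mode, the only polarity-matched one, since the 5-exo alternative would attack the fully substituted α-carbon C-8. C-10 is set by a chair-like transition state with the C-5 side chain equatorial on ring A and the new bond formed equatorially, which should give the trans ring fusion as in radical polyene cyclizations; C-9 follows from the (Z)-acrylate, which places C-11 equatorial (β) and H-9 α, while the C-6 hydroxyl sits equatorial. Both C-7 epimers converge because C-7 becomes sp2. The step needs hydrogen-atom transfer to the electron-rich ring alkene in preference to the electron-poor acrylate, which the polarity of the iron hydride and the fast intramolecular trap should secure.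

Step 10
Reactants: 14 tert-butyl (1R,4S,4aS,8aR)-1-(2-bromoethyl)-4-hydroxy-5,5,8a-trimethyl-1,4,4a,5,6,7,8,8a-octahydronaphthalene-2-carboxylate
Product: 15 tert-butyl (1R,4S,4aS,8aR)-1-(2-bromoethyl)-5,5,8a-trimethyl-4-{[(2E)-2-methylbut-2-enoyl]oxy}-1,4,4a,5,6,7,8,8a-octahydronaphthalene-2-carboxylate
Conditions: tigloyl chloride, pyridine, DMAP, CH2Cl2, 0 °C to rt
Reagents that add atoms: tigloyl chloride, C/C=C(\C)C(Cl)=O
Why: DMAP-catalysed esterification of the equatorial 6α-hydroxyl proceeds with retention at C-6; pyridine in place of a trialkylamine limits vinylketene formation, so the (E)-2-methylbut-2-enoate should be kept.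

Step 11
Reactants: 15 tert-butyl (1R,4S,4aS,8aR)-1-(2-bromoethyl)-5,5,8a-trimethyl-4-{[(2E)-2-methylbut-2-enoyl]oxy}-1,4,4a,5,6,7,8,8a-octahydronaphthalene-2-carboxylate; 16 3-bromofuran-2(5H)-one
Product: 18 tert-butyl (1R,4S,4aS,8aR)-5,5,8a-trimethyl-4-{[(2E)-2-methylbut-2-enoyl]oxy}-1-[2-(2-oxo-2,5-dihydrofuran-3-yl)ethyl]-1,4,4a,5,6,7,8,8a-octahydronaphthalene-2-carboxylate, via alkylzinc bromide 17 (not isolated)
Conditions: Zn dust, LiCl, THF, 50 °C; then 16, Pd(OAc)2 (5 mol %), SPhos (10 mol %), THF, rt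
Reagents that add atoms: none
Why: Negishi cross-coupling: LiCl-assisted insertion of zinc into the primary C–Br bond gives an alkylzinc that tolerates the three esters, and palladium-catalysed sp3–sp2 coupling with the α-bromobutenolide joins C-12 to C-13, bringing in the lactone as a ready-made ring.

Step 12
Reactants: 18 tert-butyl (1R,4S,4aS,8aR)-5,5,8a-trimethyl-4-{[(2E)-2-methylbut-2-enoyl]oxy}-1-[2-(2-oxo-2,5-dihydrofuran-3-yl)ethyl]-1,4,4a,5,6,7,8,8a-octahydronaphthalene-2-carboxylate
Product: 19 (1R,4S,4aS,8aR)-5,5,8a-trimethyl-4-{[(2E)-2-methylbut-2-enoyl]oxy}-1-[2-(2-oxo-2,5-dihydrofuran-3-yl)ethyl]-1,4,4a,5,6,7,8,8a-octahydronaphthalene-2-carboxylic acid (CNP0245290.2; 5S,6S,9R,10R in labdane numbering)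
Conditions: CF3CO2H/CH2Cl2 (1:4), 0 °C
Reagents that add atoms: none
Why: Acidolysis of the tert-butyl ester (E1 loss of isobutene) frees the C-17 acid; the tiglate, the butenolide and the allylic C6–O bond should survive because the allyl cation would be destabilized by the C-8 carboxyl.

Compound list

1 | 2,4,4-trimethylcyclohex-2-en-1-one | CC1=CC(C)(C)CCC1=O | starting material
2 | (1S)-2,4,4-trimethylcyclohex-2-en-1-ol | O[C@H]1CCC(C)(C)C=C1C | intermediate
3 | (1S)-2,4,4-trimethylcyclohex-2-en-1-yl acetate | CC(=O)O[C@H]1CCC(C)(C)C=C1C | intermediate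
4 | 4,4,5,5-tetramethyl-2-[(1R)-2,4,4-trimethylcyclohex-2-en-1-yl]-1,3,2-dioxaborolane | CC1(C)OB(OC1(C)C)[C@@H]1CCC(C)(C)C=C1C | intermediate
5 | 4-bromobut-1-yne | C#CCCBr | starting material
6 | (4-bromobut-1-yn-1-yl)lithium | [Li]C#CCCBr | intermediate (not isolated)
7 | tert-butyl 5-bromopent-2-ynoate | CC(C)(C)OC(=O)C#CCCBr | intermediate
8 | 2,2-dimethoxyacetaldehyde | COC(OC)C=O | starting material
9 | tert-butyl (2E)-5-bromo-2-[bis(2-methylpropyl)alumanyl]pent-2-enoate (vinylalane, H and Al cis) | CC(C)C[Al](CC(C)C)/C(=C/CCBr)C(=O)OC(C)(C)C | intermediate (not isolated)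
10 | tert-butyl (2Z)-5-bromo-2-(1-hydroxy-2,2-dimethoxyethyl)pent-2-enoate (racemic) | COC(OC)C(O)/C(=C/CCBr)C(=O)OC(C)(C)C | intermediate
11 | tert-butyl (2Z)-5-bromo-2-[1-(2,2-dimethylpropanoyloxy)-2,2-dimethoxyethyl]pent-2-enoate (racemic) | COC(OC)C(OC(=O)C(C)(C)C)/C(=C/CCBr)C(=O)OC(C)(C)C | intermediate
12 | tert-butyl (2Z)-5-bromo-2-[1-(2,2-dimethylpropanoyloxy)-2-oxoethyl]pent-2-enoate (racemic) | O=CC(OC(=O)C(C)(C)C)/C(=C/CCBr)C(=O)OC(C)(C)C | intermediate
13 | tert-butyl (2Z)-5-bromo-2-{(2R)-1-(2,2-dimethylpropanoyloxy)-2-hydroxy-2-[(1S)-2,6,6-trimethylcyclohex-2-en-1-yl]ethyl}pent-2-enoate (both epimers at the pivaloyloxy carbon) | CC1=CCCC(C)(C)[C@@H]1[C@@H](O)C(OC(=O)C(C)(C)C)/C(=C/CCBr)C(=O)OC(C)(C)C | intermediate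
14 | tert-butyl (1R,4S,4aS,8aR)-1-(2-bromoethyl)-4-hydroxy-5,5,8a-trimethyl-1,4,4a,5,6,7,8,8a-octahydronaphthalene-2-carboxylate | O[C@H]1C=C(C(=O)OC(C)(C)C)[C@H](CCBr)[C@@]2(C)CCCC(C)(C)[C@H]12 | intermediate
15 | tert-butyl (1R,4S,4aS,8aR)-1-(2-bromoethyl)-5,5,8a-trimethyl-4-{[(2E)-2-methylbut-2-enoyl]oxy}-1,4,4a,5,6,7,8,8a-octahydronaphthalene-2-carboxylate | C/C=C(\C)C(=O)O[C@H]1C=C(C(=O)OC(C)(C)C)[C@H](CCBr)[C@@]2(C)CCCC(C)(C)[C@H]12 | intermediate
16 | 3-bromofuran-2(5H)-one | BrC1=CCOC1=O | starting material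
17 | alkylzinc bromide of 15 (C-12 zinc bromide) | C/C=C(\C)C(=O)O[C@H]1C=C(C(=O)OC(C)(C)C)[C@H](CC[Zn]Br)[C@@]2(C)CCCC(C)(C)[C@H]12 | intermediate (not isolated)
18 | tert-butyl (1R,4S,4aS,8aR)-5,5,8a-trimethyl-4-{[(2E)-2-methylbut-2-enoyl]oxy}-1-[2-(2-oxo-2,5-dihydrofuran-3-yl)ethyl]-1,4,4a,5,6,7,8,8a-octahydronaphthalene-2-carboxylate | C/C=C(\C)C(=O)O[C@H]1C=C(C(=O)OC(C)(C)C)[C@H](CCC2=CCOC2=O)[C@@]2(C)CCCC(C)(C)[C@H]12 | intermediate
19 | (1R,4S,4aS,8aR)-5,5,8a-trimethyl-4-{[(2E)-2-methylbut-2-enoyl]oxy}-1-[2-(2-oxo-2,5-dihydrofuran-3-yl)ethyl]-1,4,4a,5,6,7,8,8a-octahydronaphthalene-2-carboxylic acid | C/C=C(\C)C(=O)O[C@H]1C=C(C(=O)O)[C@H](CCC2=CCOC2=O)[C@@]2(C)CCCC(C)(C)[C@H]12 | target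

Total step count: 12. Longest linear sequence: 9 steps (5 to 19, steps 4 to 12); the ring A branch (steps 1 to 3) joins at step 8.

Steps most likely to fail

Step 9. The iron hydride may reduce the C-10 radical (net hydrogenation) or attack the acrylate before the 6-endo closure, or the pivalate may shift to O-6 and no longer leave. The fallback generates the same radical without any metal hydride, by photoredox decarboxylation of a tertiary oxalate. It sets out from 13: acylation with tigloyl chloride (pyridine, DMAP) should give the 6-O-tigloyl 7-O-pivaloyl diester F1. Oxymercuration–demercuration (Hg(OAc)2, THF/H2O; then NaBH4) should hydrate the ring alkene at C-10 to the tertiary alcohol F2. Methyl chlorooxoacetate (pyridine, DMAP) should give the methyl oxalate F3, and one equivalent of CsOH (THF/H2O) the caesium oxalate F4. Irradiation with blue light and Ir[dF(CF3)ppy]2(dtbbpy)PF6 in DME/DMF/H2O should release the C-10 radical with loss of two CO2 and close ring B; the enolate formed by reduction with the reduced photocatalyst expels the pivalate. The fallback comes back to the route at 15, so step 10 is not needed.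

Step 3. The π-allyl palladium intermediate may scramble and erode the enantiopurity, eliminate β-hydride to the diene, or couple with the allylboronate already formed. The fallback moves the enantiocontrol from the boronate to the allylboration. It sets out from 1: Luche reduction (NaBH4, CeCl3·7H2O, MeOH) gives racemic 2,4,4-trimethylcyclohex-2-en-1-ol F5, and SOCl2/pyridine gives racemic 6-chloro-1,3,3-trimethylcyclohex-1-ene F6. Barbier magnesiation (Mg, THF) in the presence of 2-isopropoxy-4,4,5,5-tetramethyl-1,3,2-dioxaborolane gives the racemic allylboronate F7. Allylboration of 12 with about 2.2 equivalents of F7 under the chiral phosphoric acid (R)-TRIP (toluene, −30 °C) is a kinetic resolution of the boronate through the same chair transition state, and comes back to the route at 13.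

Step 11. Zinc insertion into the primary bromide may be slow, zerovalent palladium may ionize the allylic tiglate, or the organozinc may add in conjugate fashion to the butenolide. The fallback builds the butenolide by enolate alkylation and sulfoxide elimination on a purchased lactone ring. It sets out from 15: Finkelstein exchange (NaI, acetone) gives the primary iodide F8. 3-(Phenylsulfanyl)oxolan-2-one F9 is made from 3-bromooxolan-2-one and thiophenol (Et3N). Its lithium enolate (LiN(SiMe3)2, THF/HMPA, −78 °C to rt) is alkylated by F8 to the α-alkyl α-phenylsulfanyl lactone F10. mCPBA (CH2Cl2, 0 °C) gives the sulfoxide F11, and thermolysis in toluene (110 °C) eliminates benzenesulfenic acid into the ring. The fallback comes back to the route at 18.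

Further compounds

F1 | step 9 | tert-butyl (2Z)-5-bromo-2-{(2R)-1-(2,2-dimethylpropanoyloxy)-2-{[(2E)-2-methylbut-2-enoyl]oxy}-2-[(1S)-2,6,6-trimethylcyclohex-2-en-1-yl]ethyl}pent-2-enoate | CC1=CCCC(C)(C)[C@@H]1[C@@H](OC(=O)/C(C)=C/C)C(OC(=O)C(C)(C)C)/C(=C/CCBr)C(=O)OC(C)(C)C
F2 | step 9 | C-10 tertiary alcohol of F1 (2-hydroxy-2,6,6-trimethylcyclohexyl, both carbinol epimers) | CC1(O)CCCC(C)(C)[C@@H]1[C@@H](OC(=O)/C(C)=C/C)C(OC(=O)C(C)(C)C)/C(=C/CCBr)C(=O)OC(C)(C)C
F3 | step 9 | methyl oxalate of F2 | COC(=O)C(=O)OC1(C)CCCC(C)(C)[C@@H]1[C@@H](OC(=O)/C(C)=C/C)C(OC(=O)C(C)(C)C)/C(=C/CCBr)C(=O)OC(C)(C)C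
F4 | step 9 | caesium oxalate of F2 | [Cs+].[O-]C(=O)C(=O)OC1(C)CCCC(C)(C)[C@@H]1[C@@H](OC(=O)/C(C)=C/C)C(OC(=O)C(C)(C)C)/C(=C/CCBr)C(=O)OC(C)(C)C
F5 | step 3 | racemic 2,4,4-trimethylcyclohex-2-en-1-ol | CC1=CC(C)(C)CCC1O
F6 | step 3 | racemic 6-chloro-1,3,3-trimethylcyclohex-1-ene | CC1=CC(C)(C)CCC1Cl
F7 | step 3 | racemic 4,4,5,5-tetramethyl-2-(2,4,4-trimethylcyclohex-2-en-1-yl)-1,3,2-dioxaborolane | CC1=CC(C)(C)CCC1B1OC(C)(C)C(C)(C)O1
F8 | step 11 | tert-butyl (1R,4S,4aS,8aR)-1-(2-iodoethyl)-5,5,8a-trimethyl-4-{[(2E)-2-methylbut-2-enoyl]oxy}-1,4,4a,5,6,7,8,8a-octahydronaphthalene-2-carboxylate | C/C=C(\C)C(=O)O[C@H]1C=C(C(=O)OC(C)(C)C)[C@H](CCI)[C@@]2(C)CCCC(C)(C)[C@H]12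
F9 | step 11 | 3-(phenylsulfanyl)oxolan-2-one | O=C1OCCC1Sc1ccccc1
F10 | step 11 | α-alkyl α-phenylsulfanyl lactone from F8 and F9 (both epimers at the lactone α-carbon) | C/C=C(\C)C(=O)O[C@H]1C=C(C(=O)OC(C)(C)C)[C@H](CCC2(Sc3ccccc3)CCOC2=O)[C@@]2(C)CCCC(C)(C)[C@H]12
F11 | step 11 | sulfoxide of F10 | C/C=C(\C)C(=O)O[C@H]1C=C(C(=O)OC(C)(C)C)[C@H](CCC2(S(=O)c3ccccc3)CCOC2=O)[C@@]2(C)CCCC(C)(C)[C@H]12
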